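## The problem

Compound 19 is a 2,6-diaryl-3,7-dioxabicyclo[3.3.0]octane. Ring A (C1–C2–O3–C4–C5) and ring B (C5–C6–O7–C8–C1) are tetrahydrofurans fused cis along C1–C5; aryl A (3-hydroxy-4,5-dimethoxyphenyl) sits on C2 and aryl B (3,4,5-trimethoxyphenyl) on C6, both on the convex face, and the configuration is (1R,2S,5R,6S). The core is twofold-symmetric, but the arenes differ by one O-methyl group, so two different aryl building blocks must be joined in a defined order and the single phenol kept masked to the end. Of the four contiguous stereocentres, C2 and C6 are benzylic ether carbons that catalytic asymmetric reduction of aryl ketones can set. C1 and C5 are locked to each other by the cis fusion and to C2 and C6 by the preference of the aryl groups for the convex face, so C2 and C6 can control C1 and C5. The benzylic C–O bonds, each para to a methoxy group, ionise under acid (epimerisation, ring opening) and are cut by hydrogenolysis; this rules out benzyl protection, late hydrogenation and strongly acidic ring closures, and the phenol must not meet base or a one-electron oxidant unprotected. The feature the plan uses is the periphery C1–C2–O3–C4–C5–C6–O7–C8, an eight-membered 1,5-dioxocane in which C1 and C5 face each other across the ring. With C4 and C8 as carbonyl groups this periphery is the cyclic double ester (diolide) of two 3-aryl-3-hydroxypropanoic acids, C1 and C5 are its two enolisable α-carbons, and one transannular C1–C5 bond would close ring A and ring B at once.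

## Retrosynthesis

**19 from 18.** The last cut is the phenol O–Si bond. A triisopropylsilyl ether should survive amide base, TiCl4, hydride and BF3 at low temperature and falls to fluoride without acid or hydrogen; a benzyl ether would need hydrogenolysis, which also attacks C2–O3 and C6–O7. The forward step only has to spare the benzylic ethers.

**18 from 16 through 17.** C4 and C8 are raised from CH2 to lactone carbonyls. Dilactone 16 has the full skeleton and all four stereocentres, and its carbonyl groups are what make C1 and C5 acidic for the key step. The forward reductions (lactone to lactol 17, lactol to ether) must leave the benzylic C–O bonds un-ionised.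

**16 from 14 through 15.** The C1–C5 bond is cut. This turns two fused γ-lactones with four stereocentres into the monocyclic diolide 14 with only the two carbinol centres C2 and C6. Cutting C1–C2 or C5–C6 instead (aldol logic) would leave a benzylic carbinol to be set against an existing ring. Cutting the C–O bonds would leave an open-chain succinate with four stereocentres. The forward step must form both lactone enolate equivalents without loss of the β-carboxylate (hence the bis(ketene silyl acetal) 15) and join the α-carbons across the ring on the faces anti to the aryl groups.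

**14 from 12 through 13.** The O3–C4 lactone bond is cut to give seco acid 12. Ring expansion of a carbocyclic diketone by double Baeyer–Villiger oxidation would avoid the medium-ring closure, but it needs one enantiomer of a diketone with two epimerisable α-aryl centres and two different aryl groups. Lactonisation takes both centres from catalytic reductions. The forward step must close an eight-membered ring faster than it oligomerises and must not eliminate the β-acyloxy group of the activated acid.

**12 from 10 through 11.** The acid is unmasked from an allyl ester and C2–H is cut back to the aryl ketone of 10. Reducing after the halves are joined means the C2 hydroxyl never needs a protecting group. The forward steps need catalyst-controlled (S) reduction that spares the allyl and benzylic esters, then neutral deallylation.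

**10 from 8 and 3 through 9.** The O7–C8 ester bond is cut. Acyl Meldrum's acid 8 carries aryl A, C2, C1 and C8; carbinol 3 carries aryl B, C6, C5 and C4. Joining a protected β-hydroxy acid to 3 by carbodiimide esterification would cost a hydroxyl protection, a saponification beside an aryl silyl ether and a later deprotection. The forward step asks only that the aroylketene 9 be trapped by a secondary benzylic alcohol under neutral conditions, with retention at C6.

**8 from 6 and 7; 6 from 4 through 5.** The C2–C1 bond comes from C-acylation of Meldrum's acid 7 by the silylated acid 6, which is made from commercial acid 4.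

**3 from 1 through 2.** C6–H comes from asymmetric transfer hydrogenation of keto ester 2, the allyl ester of commercial 1; the allyl group is installed here because it is the ester that can later be removed selectively.

## Roads not taken

**Alternative 1:** The cut is C1–C2 and C5–C6 on a chiral-pool butenolide. Lithiated dithiane A2 would add to the β-carbon of the glutamic-acid-derived butenolide A1 anti to the trityloxymethyl group, and the enolate would be trapped by aldehyde A3 to give the trans,trans lactone A4.
- Merits: a three-component, one-pot union of known type with reliable trans induction at C1 and C5.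
- Weak points: no ring of the target is closed; the C6 carbinol is not controlled; the dithiane must be unmasked beside electron-rich arenes and the ketone reduced; the extra carbon of A1 must be excised; and both ether rings are then closed through benzylic cations under thermodynamic control.
- Comparison: this road is safer step for step and tolerates poor carbinol selectivity. The chosen plan sets against it a key step that makes both rings and both bridgehead centres at once, benzylic centres fixed by catalysis and never ionised, and no auxiliary carbon to remove.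

**Alternative 2:** The cut is C4–C5 and C1–C2 (a cyclobutane), followed by insertion of O3. Sensitised [2+2] photocycloaddition of butenolide A5 with ketene acetal A6 would give the cyclobutane-fused lactone A7, anti to aryl B; ketal hydrolysis and Baeyer–Villiger oxidation (benzylic migration, retention) would give the same dilactone 16.
- Merits: it is shorter on paper than the chosen plan, and C2 can be equilibrated to the exo position at the cyclobutanone stage.
- Weak points: A6 is an electron-rich styrene that can quench the excited enone by energy or electron transfer, so regiochemistry and efficiency are uncertain; A6 is acid-labile; the γ-hydrogen of A5 is benzylic and vinylogously acidic, so its single stereocentre is easily lost.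
- Comparison: in step count this road is better. The chosen plan offers two robust, catalyst-set carbinol centres and purely thermal chemistry.

**Alternative 3:** The cut is C6–O7 (with C5–H). Acid would convert the arylidene lactone A8 into a C6 cation that the C8 hydroxyl captures, and protonation at C5 would give the cis-fused furofuranone A9.
- Merits: closure under thermodynamic control places aryl B exo; only one carbonyl remains to be removed.
- Weak points: the step closes one ring and makes no skeletal C–C bond; A8 already needs ring A with C1 and C2 set; the cation is stabilised only by a para-methoxy group twisted by two neighbours; the same acid can ionise C2–O3.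
- Comparison: the reaction type is better known, but the key step builds less and the route to A8 is long. The chosen plan accepts more risk for a step that creates two rings, one C–C bond and two stereocentres.

Key step: step 9

Assumption: the (S,S)-TsDPEN ruthenium catalyst is taken to reduce aroylacetates with the same facial sense as acetophenone (hydride to the Re face, (S)-carbinol); were the sense opposite, the (R,R) ligand would be used in steps 2 and 6.

## Steps

Step 1
Reactants: 1 ethyl 3-oxo-3-(3,4,5-trimethoxyphenyl)propanoate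
Product: 2 prop-2-enyl 3-oxo-3-(3,4,5-trimethoxyphenyl)propanoate
Conditions: allyl alcohol (5 equiv), DMAP (0.2 equiv), toluene, reflux, 4 Å sieves (removal of EtOH)
Reagents that add atoms: prop-2-en-1-ol (allyl alcohol), C=CCO
Why: DMAP-catalysed transesterification of a β-keto ester is a standard exchange driven by removal of ethanol. The allyl ester is the acid mask that can later be removed without touching a benzylic ester or an aryl silyl ether.

Step 2
Reactants: 2 prop-2-enyl 3-oxo-3-(3,4,5-trimethoxyphenyl)propanoate
Product: 3 prop-2-enyl (3S)-3-hydroxy-3-(3,4,5-trimethoxyphenyl)propanoate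
Conditions: RuCl[(S,S)-TsDPEN](p-cymene) (1 mol %), HCO2H/Et3N (5:2), DMF, 40 °C
Reagents that add atoms: none
Why: Noyori asymmetric transfer hydrogenation of an aryl β-keto ester; the (S,S) catalyst should deliver hydride to the Re face of the aryl ketone and set C6 as (S). Formate as reductant should leave the allyl C=C untouched.

Step 3
Reactants: 4 3-hydroxy-4,5-dimethoxybenzoic acid
Product: 6 4,5-dimethoxy-3-[(triisopropylsilyl)oxy]benzoic acid, via bis-silylated silyl ester 5 (not isolated)
Conditions: i-Pr3SiCl (2.3 equiv), imidazole, DMF, rt; then AcOH/THF/H2O, rt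
Reagents that add atoms: chlorotri(propan-2-yl)silane (triisopropylsilyl chloride), CC(C)[Si](Cl)(C(C)C)C(C)C
Why: Imidazole-mediated silylation covers phenol and acid; the silyl ester is far more labile than the aryl silyl ether and should be hydrolysed selectively by aqueous acetic acid.

Step 4
Reactants: 6 4,5-dimethoxy-3-[(triisopropylsilyl)oxy]benzoic acid; 7 2,2-dimethyl-1,3-dioxane-4,6-dione (Meldrum's acid)
Product: 8 5-{[4,5-dimethoxy-3-(triisopropylsilyloxy)phenyl](hydroxy)methylidene}-2,2-dimethyl-1,3-dioxane-4,6-dione
Conditions: DCC, DMAP, CH2Cl2, 0 °C to rt; dilute HCl wash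
Reagents that add atoms: none
Why: Carbodiimide-mediated C-acylation of Meldrum's acid by a carboxylic acid is the standard entry to acyl Meldrum's acids; it forms the C2–C1 bond and brings in C1 and C8.

Step 5
Reactants: 8 5-{[4,5-dimethoxy-3-(triisopropylsilyloxy)phenyl](hydroxy)methylidene}-2,2-dimethyl-1,3-dioxane-4,6-dione; 3 prop-2-enyl (3S)-3-hydroxy-3-(3,4,5-trimethoxyphenyl)propanoate
Product: 10 (1S)-3-oxo-3-(prop-2-enyloxy)-1-(3,4,5-trimethoxyphenyl)propyl 3-[4,5-dimethoxy-3-(triisopropylsilyloxy)phenyl]-3-oxopropanoate, via aroylketene 9 (not isolated)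
Conditions: toluene, 90 °C (8 in slight excess)
Reagents that add atoms: none
Why: Thermolysis of an acyl Meldrum's acid releases an acylketene that a secondary alcohol traps as the β-keto ester. The medium is neutral, so the β-acyloxy ester cannot eliminate, and acylation at oxygen retains C6.

Step 6
Reactants: 10 (1S)-3-oxo-3-(prop-2-enyloxy)-1-(3,4,5-trimethoxyphenyl)propyl 3-[4,5-dimethoxy-3-(triisopropylsilyloxy)phenyl]-3-oxopropanoate
Product: 11 (1S)-3-oxo-3-(prop-2-enyloxy)-1-(3,4,5-trimethoxyphenyl)propyl (3S)-3-[4,5-dimethoxy-3-(triisopropylsilyloxy)phenyl]-3-hydroxypropanoate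
Conditions: RuCl[(S,S)-TsDPEN](p-cymene) (2 mol %), HCO2H/Et3N (5:2), DMF, 40 °C
Reagents that add atoms: none
Why: The same asymmetric transfer hydrogenation, now on the aryl A ketone; the catalyst and not the remote C6 centre should set C2 as (S). The weakly acidic medium should not provoke β-elimination or acyl migration.

Step 7
Reactants: 11 (1S)-3-oxo-3-(prop-2-enyloxy)-1-(3,4,5-trimethoxyphenyl)propyl (3S)-3-[4,5-dimethoxy-3-(triisopropylsilyloxy)phenyl]-3-hydroxypropanoate
Product: 12 (3S)-3-{[(3S)-3-[4,5-dimethoxy-3-(triisopropylsilyloxy)phenyl]-3-hydroxypropanoyl]oxy}-3-(3,4,5-trimethoxyphenyl)propanoic acid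
Conditions: Pd(PPh3)4 (5 mol %), morpholine, THF, rt; dilute citric acid work-up
Reagents that add atoms: none
Why: Tsuji–Trost deallylation: zerovalent palladium ionises only the allyl ester and morpholine takes up the allyl group. The benzylic ester, the carbinol and the aryl silyl ether should not react.

Step 8
Reactants: 12 (3S)-3-{[(3S)-3-[4,5-dimethoxy-3-(triisopropylsilyloxy)phenyl]-3-hydroxypropanoyl]oxy}-3-(3,4,5-trimethoxyphenyl)propanoic acid
Product: 14 (4S,8S)-4-[4,5-dimethoxy-3-(triisopropylsilyloxy)phenyl]-8-(3,4,5-trimethoxyphenyl)-1,5-dioxocane-2,6-dione, via mixed anhydride 13 (not isolated)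
Conditions: 2-methyl-6-nitrobenzoic anhydride (1.5 equiv), DMAP (6 equiv), toluene, 60 °C, 12 added over 16 h to 1 mM
Reagents that add atoms: none
Why: Shiina macrolactonisation is an established activation for eight-membered lactones; slow addition keeps the acylpyridinium dilute so that ring closure can compete with oligomerisation. Acylation at oxygen leaves C2 and C6 as (S).

Step 9
Reactants: 14 (4S,8S)-4-[4,5-dimethoxy-3-(triisopropylsilyloxy)phenyl]-8-(3,4,5-trimethoxyphenyl)-1,5-dioxocane-2,6-dione
Product: 16 (1S,2S,5S,6S)-2-[4,5-dimethoxy-3-(triisopropylsilyloxy)phenyl]-6-(3,4,5-trimethoxyphenyl)-3,7-dioxabicyclo[3.3.0]octane-4,8-dione, via bis(ketene silyl acetal) 15 (not isolated)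
Conditions: LiN(SiMe3)2 (2.5 equiv) added to 14 and Me3SiCl (6 equiv), THF, −78 °C; volatiles removed, CH2Cl2; TiCl4 (3 equiv), −78 to −30 °C
Reagents that add atoms: none
Why: Proposed new method: transannular oxidative coupling of the two ester α-carbons of an eight-membered diolide; the closest known reaction type is the TiCl4- or copper-salt-mediated oxidative coupling of ketene silyl acetals and ester enolates to succinates, known between molecules and within open-chain tethers but not across a ring. Enolisation with internal Me3SiCl quench should turn both lactone units into ketene silyl acetals before either enolate can expel its β-carboxylate; Si-to-Ti exchange then gives a trichlorotitanium enolate whose Ti–O homolysis (tetravalent to trivalent titanium) leaves an α-acyl radical at C1 that attacks C5 of the facing ketene acetal, and a second TiCl4 oxidises the resulting acetal radical to the second carbonyl. The one bond C1–C5 closes ring A and ring B together: for the attacking carbon it is 5-exo-trig with respect to the ring that contains only the attacked carbon and formally 5-endo-trig with respect to the other, the pattern of transannular 1,5-closures of cycloocta-1,5-dienes to cis-bicyclo[3.3.0]octanes. C1 and C5 are tied to each other by the cis fusion that the bicyclic skeleton enforces, so only two diastereomers are possible. C2 (S) and C6 (S) decide between them: in the tub-shaped 15 both aryl groups sit pseudo-equatorial and each α-carbon bonds on the face anti to its neighbouring aryl group, which is the exo,exo isomer 16, whereas the other isomer would force both aryl groups onto the concave face. The step needs C–C coupling to beat β-elimination, Lewis-acid ionisation of the benzylic C–O bonds and intermolecular coupling; the ring holds C1 and C5 within contact distance, and in situ silylation and low temperature guard against the rest.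

Step 10
Reactants: 16 (1S,2S,5S,6S)-2-[4,5-dimethoxy-3-(triisopropylsilyloxy)phenyl]-6-(3,4,5-trimethoxyphenyl)-3,7-dioxabicyclo[3.3.0]octane-4,8-dione
Product: 17 (1S,2S,5S,6S)-2-[4,5-dimethoxy-3-(triisopropylsilyloxy)phenyl]-6-(3,4,5-trimethoxyphenyl)-3,7-dioxabicyclo[3.3.0]octane-4,8-diol (mixture of lactol epimers at C4 and C8)
Conditions: i-Bu2AlH (2.4 equiv), CH2Cl2, −78 °C; aq. potassium sodium tartrate (KNaC4H4O6)
Reagents that add atoms: none
Why: Partial reduction of γ-lactones to lactols with i-Bu2AlH at −78 °C is standard, the tetrahedral aluminate persisting until work-up. The aryl silyl ether and the four stereocentres are not involved.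

Step 11
Reactants: 17 (1S,2S,5S,6S)-2-[4,5-dimethoxy-3-(triisopropylsilyloxy)phenyl]-6-(3,4,5-trimethoxyphenyl)-3,7-dioxabicyclo[3.3.0]octane-4,8-diol
Product: 18 (1R,2S,5R,6S)-2-[4,5-dimethoxy-3-(triisopropylsilyloxy)phenyl]-6-(3,4,5-trimethoxyphenyl)-3,7-dioxabicyclo[3.3.0]octane
Conditions: Et3SiH (6 equiv), BF3·OEt2 (4 equiv), CH2Cl2, −78 to −40 °C
Reagents that add atoms: none
Why: Ionic hydrogenation of lactols through cyclic oxocarbenium ions is the standard lactol-to-ether reduction. C4 and C8 end as CH2, and C1, C2, C5 and C6 stay untouched as long as the low temperature keeps the benzylic C–O bonds from ionising.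

Step 12
Reactants: 18 (1R,2S,5R,6S)-2-[4,5-dimethoxy-3-(triisopropylsilyloxy)phenyl]-6-(3,4,5-trimethoxyphenyl)-3,7-dioxabicyclo[3.3.0]octane
Product: 19 (1R,2S,5R,6S)-2-(3-hydroxy-4,5-dimethoxyphenyl)-6-(3,4,5-trimethoxyphenyl)-3,7-dioxabicyclo[3.3.0]octane
Conditions: Bu4NF (1.1 equiv), THF, 0 °C; aq. NH4Cl
Reagents that add atoms: none
Why: Fluoride cleavage of an aryl silyl ether needs neither acid nor hydrogen, so the benzylic ethers and all stereocentres should be unaffected.

## Compound list

1 | ethyl 3-oxo-3-(3,4,5-trimethoxyphenyl)propanoate | CCOC(=O)CC(=O)c1cc(OC)c(OC)c(OC)c1 | starting material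
2 | prop-2-enyl 3-oxo-3-(3,4,5-trimethoxyphenyl)propanoate | C=CCOC(=O)CC(=O)c1cc(OC)c(OC)c(OC)c1 | intermediate
3 | prop-2-enyl (3S)-3-hydroxy-3-(3,4,5-trimethoxyphenyl)propanoate | C=CCOC(=O)C[C@H](O)c1cc(OC)c(OC)c(OC)c1 | intermediate
4 | 3-hydroxy-4,5-dimethoxybenzoic acid | COc1cc(C(=O)O)cc(O)c1OC | starting material
5 | triisopropylsilyl 4,5-dimethoxy-3-[(triisopropylsilyl)oxy]benzoate (formed in the flask, not isolated) | COc1cc(C(=O)O[Si](C(C)C)(C(C)C)C(C)C)cc(O[Si](C(C)C)(C(C)C)C(C)C)c1OC | intermediate
6 | 4,5-dimethoxy-3-[(triisopropylsilyl)oxy]benzoic acid | COc1cc(C(=O)O)cc(O[Si](C(C)C)(C(C)C)C(C)C)c1OC | intermediate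
7 | 2,2-dimethyl-1,3-dioxane-4,6-dione (Meldrum's acid) | CC1(C)OC(=O)CC(=O)O1 | starting material
8 | 5-{[4,5-dimethoxy-3-(triisopropylsilyloxy)phenyl](hydroxy)methylidene}-2,2-dimethyl-1,3-dioxane-4,6-dione | CC1(C)OC(=O)C(=C(O)c2cc(OC)c(OC)c(O[Si](C(C)C)(C(C)C)C(C)C)c2)C(=O)O1 | intermediate
9 | 3-[4,5-dimethoxy-3-(triisopropylsilyloxy)phenyl]-3-oxoprop-1-en-1-one (aroylketene, not isolated) | O=C=CC(=O)c1cc(OC)c(OC)c(O[Si](C(C)C)(C(C)C)C(C)C)c1 | intermediate
10 | (1S)-3-oxo-3-(prop-2-enyloxy)-1-(3,4,5-trimethoxyphenyl)propyl 3-[4,5-dimethoxy-3-(triisopropylsilyloxy)phenyl]-3-oxopropanoate | C=CCOC(=O)C[C@H](OC(=O)CC(=O)c1cc(OC)c(OC)c(O[Si](C(C)C)(C(C)C)C(C)C)c1)c1cc(OC)c(OC)c(OC)c1 | intermediate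
11 | (1S)-3-oxo-3-(prop-2-enyloxy)-1-(3,4,5-trimethoxyphenyl)propyl (3S)-3-[4,5-dimethoxy-3-(triisopropylsilyloxy)phenyl]-3-hydroxypropanoate | C=CCOC(=O)C[C@H](OC(=O)C[C@H](O)c1cc(OC)c(OC)c(O[Si](C(C)C)(C(C)C)C(C)C)c1)c1cc(OC)c(OC)c(OC)c1 | intermediate
12 | (3S)-3-{[(3S)-3-[4,5-dimethoxy-3-(triisopropylsilyloxy)phenyl]-3-hydroxypropanoyl]oxy}-3-(3,4,5-trimethoxyphenyl)propanoic acid | OC(=O)C[C@H](OC(=O)C[C@H](O)c1cc(OC)c(OC)c(O[Si](C(C)C)(C(C)C)C(C)C)c1)c1cc(OC)c(OC)c(OC)c1 | intermediate
13 | mixed anhydride of 12 and 2-methyl-6-nitrobenzoic acid (not isolated) | Cc1cccc([N+](=O)[O-])c1C(=O)OC(=O)C[C@H](OC(=O)C[C@H](O)c1cc(OC)c(OC)c(O[Si](C(C)C)(C(C)C)C(C)C)c1)c1cc(OC)c(OC)c(OC)c1 | intermediate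
14 | (4S,8S)-4-[4,5-dimethoxy-3-(triisopropylsilyloxy)phenyl]-8-(3,4,5-trimethoxyphenyl)-1,5-dioxocane-2,6-dione | COc1cc(cc(O[Si](C(C)C)(C(C)C)C(C)C)c1OC)[C@H]1OC(=O)C[C@H](OC(=O)C1)c1cc(OC)c(OC)c(OC)c1 | intermediate
15 | (4S,8S)-4-[4,5-dimethoxy-3-(triisopropylsilyloxy)phenyl]-8-(3,4,5-trimethoxyphenyl)-2,6-bis(trimethylsilyloxy)-4H,8H-1,5-dioxocine (not isolated) | COc1cc(cc(O[Si](C(C)C)(C(C)C)C(C)C)c1OC)[C@H]1O/C(O[Si](C)(C)C)=C\[C@H](O/C(O[Si](C)(C)C)=C\1)c1cc(OC)c(OC)c(OC)c1 | intermediate
16 | (1S,2S,5S,6S)-2-[4,5-dimethoxy-3-(triisopropylsilyloxy)phenyl]-6-(3,4,5-trimethoxyphenyl)-3,7-dioxabicyclo[3.3.0]octane-4,8-dione | COc1cc(cc(O[Si](C(C)C)(C(C)C)C(C)C)c1OC)[C@H]1OC(=O)[C@H]2[C@@H]1C(=O)O[C@@H]2c1cc(OC)c(OC)c(OC)c1 | intermediate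
17 | (1S,2S,5S,6S)-2-[4,5-dimethoxy-3-(triisopropylsilyloxy)phenyl]-6-(3,4,5-trimethoxyphenyl)-3,7-dioxabicyclo[3.3.0]octane-4,8-diol (lactol epimers at C4 and C8) | COc1cc(cc(O[Si](C(C)C)(C(C)C)C(C)C)c1OC)[C@H]1OC(O)[C@H]2[C@@H]1C(O)O[C@@H]2c1cc(OC)c(OC)c(OC)c1 | intermediate
18 | (1R,2S,5R,6S)-2-[4,5-dimethoxy-3-(triisopropylsilyloxy)phenyl]-6-(3,4,5-trimethoxyphenyl)-3,7-dioxabicyclo[3.3.0]octane | COc1cc(cc(O[Si](C(C)C)(C(C)C)C(C)C)c1OC)[C@H]1OC[C@H]2[C@@H]1CO[C@@H]2c1cc(OC)c(OC)c(OC)c1 | intermediate
19 | (1R,2S,5R,6S)-2-(3-hydroxy-4,5-dimethoxyphenyl)-6-(3,4,5-trimethoxyphenyl)-3,7-dioxabicyclo[3.3.0]octane | COc1cc([C@H]2OC[C@H]3[C@@H]2CO[C@@H]3c2cc(OC)c(OC)c(OC)c2)cc(O)c1OC | target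

## Step count and least certain steps

Total: 12 steps. Longest linear sequence: 10 steps (from 4 through steps 3–12, or from 1 through steps 1, 2 and 5–12).

**Step 9 (key step).** Three processes threaten it. Either lactone enolate may expel its benzylic carboxylate (E1cB ring opening to a cinnamate) before it is silylated. TiCl4 may ionise the benzylic C–O bonds. The two titanium enolates may couple between molecules or simply be protonated if their faces do not meet across the ring.

The fallback uses known chemistry, sets out from 1 and 8 and returns at 16. It makes the C1–C5 bond at the β-keto ester level, where the enolates carry no β-leaving group. Thermolysis of 8 in ethanol would give ethyl 3-[4,5-dimethoxy-3-(triisopropylsilyloxy)phenyl]-3-oxopropanoate F1. Bromination of 1 (NBS, CH2Cl2) would give ethyl 2-bromo-3-oxo-3-(3,4,5-trimethoxyphenyl)propanoate F2. Alkylation of the sodium enolate of F1 (NaH, THF) with F2, the classical entry to 2,3-diacylsuccinates, would give diethyl 2-[4,5-dimethoxy-3-(triisopropylsilyloxy)benzoyl]-3-(3,4,5-trimethoxybenzoyl)butanedioate F3. Transfer hydrogenation of both aryl ketones with the catalyst of step 2 would give diethyl 2-{(S)-[4,5-dimethoxy-3-(triisopropylsilyloxy)phenyl](hydroxy)methyl}-3-[(S)-hydroxy(3,4,5-trimethoxyphenyl)methyl]butanedioate F4. Its two γ-hydroxy ester units lactonise crosswise (TsOH, then a trace of DBU) to 16. C2 and C6 are fixed by the catalyst and C1 and C5 are both α to carbonyl groups, so equilibration should drain into the exo,exo cis-fused dilactone.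

**Step 8.** Oligomerisation is likely to outrun ring closure, because the in-chain ester must turn from its s-trans to its s-cis form before the chain ends can meet. The activated acyl group may also lose its β-acyloxy substituent by E1cB.

The fallback sets out from 10 and returns at 14. It closes the ring at the alkyl C–O bond instead, so no activated β-acyloxy acyl group is formed. Reduction of 10 with the (R,R) catalyst would give prop-2-enyl (3S)-3-{[(3R)-3-[4,5-dimethoxy-3-(triisopropylsilyloxy)phenyl]-3-hydroxypropanoyl]oxy}-3-(3,4,5-trimethoxyphenyl)propanoate F5. Deallylation as in step 7 would give (3S)-3-{[(3R)-3-[4,5-dimethoxy-3-(triisopropylsilyloxy)phenyl]-3-hydroxypropanoyl]oxy}-3-(3,4,5-trimethoxyphenyl)propanoic acid F6. Mitsunobu lactonisation (PPh3, diisopropyl azodicarboxylate, toluene, high dilution) would close the ring with inversion at C2 to give 14. This closure removes the elimination pathway but not the ring-size handicap; if neither closure delivers 14, the route continues through the fallback given for step 9, which does not pass through 14.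

**Step 11.** BF3 may ionise the benzylic C2–O3 or C6–O7 bond of the lactol or of the oxocarbenium ion; this would lead to epimerisation at C2 or C6 or to reductive ring opening by Et3SiH.

The fallback sets out from 16 and returns at 18; it avoids cations altogether. LiAlH4 in THF would reduce 16 to (1S,2R,3R,4S)-1-[4,5-dimethoxy-3-(triisopropylsilyloxy)phenyl]-2,3-bis(hydroxymethyl)-4-(3,4,5-trimethoxyphenyl)butane-1,4-diol F7. MsCl (2.1 equiv) in pyridine at −20 °C would sulfonylate the two primary hydroxyls to give the bis(methanesulfonate) F8. The benzylic hydroxyls then displace the primary sulfonates by SN2 on warming, closing ring A and ring B with retention at C2 and C6 to give 18.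

## Further compounds

F1 | step 9 | ethyl 3-[4,5-dimethoxy-3-(triisopropylsilyloxy)phenyl]-3-oxopropanoate | CCOC(=O)CC(=O)c1cc(OC)c(OC)c(O[Si](C(C)C)(C(C)C)C(C)C)c1
F2 | step 9 | ethyl 2-bromo-3-oxo-3-(3,4,5-trimethoxyphenyl)propanoate (racemic, enolisable) | CCOC(=O)C(Br)C(=O)c1cc(OC)c(OC)c(OC)c1
F3 | step 9 | diethyl 2-[4,5-dimethoxy-3-(triisopropylsilyloxy)benzoyl]-3-(3,4,5-trimethoxybenzoyl)butanedioate (epimers at the two enolisable carbons) | CCOC(=O)C(C(=O)c1cc(OC)c(OC)c(O[Si](C(C)C)(C(C)C)C(C)C)c1)C(C(=O)OCC)C(=O)c1cc(OC)c(OC)c(OC)c1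
F4 | step 9 | diethyl 2-{(S)-[4,5-dimethoxy-3-(triisopropylsilyloxy)phenyl](hydroxy)methyl}-3-[(S)-hydroxy(3,4,5-trimethoxyphenyl)methyl]butanedioate (epimers at the two succinate carbons) | CCOC(=O)C([C@H](O)c1cc(OC)c(OC)c(O[Si](C(C)C)(C(C)C)C(C)C)c1)C(C(=O)OCC)[C@H](O)c1cc(OC)c(OC)c(OC)c1
F5 | step 8 | prop-2-enyl (3S)-3-{[(3R)-3-[4,5-dimethoxy-3-(triisopropylsilyloxy)phenyl]-3-hydroxypropanoyl]oxy}-3-(3,4,5-trimethoxyphenyl)propanoate | C=CCOC(=O)C[C@H](OC(=O)C[C@@H](O)c1cc(OC)c(OC)c(O[Si](C(C)C)(C(C)C)C(C)C)c1)c1cc(OC)c(OC)c(OC)c1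
F6 | step 8 | (3S)-3-{[(3R)-3-[4,5-dimethoxy-3-(triisopropylsilyloxy)phenyl]-3-hydroxypropanoyl]oxy}-3-(3,4,5-trimethoxyphenyl)propanoic acid | OC(=O)C[C@H](OC(=O)C[C@@H](O)c1cc(OC)c(OC)c(O[Si](C(C)C)(C(C)C)C(C)C)c1)c1cc(OC)c(OC)c(OC)c1
F7 | step 11 | (1S,2R,3R,4S)-1-[4,5-dimethoxy-3-(triisopropylsilyloxy)phenyl]-2,3-bis(hydroxymethyl)-4-(3,4,5-trimethoxyphenyl)butane-1,4-diol | COc1cc(cc(O[Si](C(C)C)(C(C)C)C(C)C)c1OC)[C@@H](O)[C@@H](CO)[C@H](CO)[C@H](O)c1cc(OC)c(OC)c(OC)c1
F8 | step 11 | bis(methanesulfonate) of F7 at the two primary hydroxyls | COc1cc(cc(O[Si](C(C)C)(C(C)C)C(C)C)c1OC)[C@@H](O)[C@@H](COS(C)(=O)=O)[C@H](COS(C)(=O)=O)[C@H](O)c1cc(OC)c(OC)c(OC)c1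
A1 | alternative 1 | (5R)-5-[(triphenylmethoxy)methyl]furan-2(5H)-one | O=C1C=C[C@H](COC(c2ccccc2)(c2ccccc2)c2ccccc2)O1
A2 | alternative 1 | 2-[4,5-dimethoxy-3-(triisopropylsilyloxy)phenyl]-1,3-dithiane | COc1cc(cc(O[Si](C(C)C)(C(C)C)C(C)C)c1OC)C1SCCCS1
A3 | alternative 1 | 3,4,5-trimethoxybenzaldehyde | COc1cc(C=O)cc(OC)c1OC
A4 | alternative 1 | trans,trans lactone: α-[hydroxy(3,4,5-trimethoxyphenyl)methyl]-β-{2-[4,5-dimethoxy-3-(triisopropylsilyloxy)phenyl]-1,3-dithian-2-yl}-γ-(trityloxymethyl)-γ-butyrolactone (carbinol drawn as one epimer) | O=C1O[C@@H](COC(c2ccccc2)(c2ccccc2)c2ccccc2)[C@H](C2(SCCCS2)c2cc(OC)c(OC)c(O[Si](C(C)C)(C(C)C)C(C)C)c2)[C@H]1[C@H](O)c1cc(OC)c(OC)c(OC)c1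
A5 | alternative 2 | (5S)-5-(3,4,5-trimethoxyphenyl)furan-2(5H)-one | O=C1C=C[C@@H](c2cc(OC)c(OC)c(OC)c2)O1
A6 | alternative 2 | 2-[4,5-dimethoxy-3-(triisopropylsilyloxy)phenyl]-1,1-dimethoxyethene | COC(OC)=Cc1cc(OC)c(OC)c(O[Si](C(C)C)(C(C)C)C(C)C)c1
A7 | alternative 2 | 7-[4,5-dimethoxy-3-(triisopropylsilyloxy)phenyl]-6,6-dimethoxy-4-(3,4,5-trimethoxyphenyl)-3-oxabicyclo[3.2.0]heptan-2-one (aryl A exo) | O=C1O[C@H](c2cc(OC)c(OC)c(OC)c2)[C@@H]2[C@H]1[C@@H](c1cc(OC)c(OC)c(O[Si](C(C)C)(C(C)C)C(C)C)c1)C2(OC)OC
A8 | alternative 3 | (3E,4R,5S)-5-[4,5-dimethoxy-3-(triisopropylsilyloxy)phenyl]-4-(hydroxymethyl)-3-[(3,4,5-trimethoxyphenyl)methylidene]oxolan-2-one | COc1cc(cc(O[Si](C(C)C)(C(C)C)C(C)C)c1OC)[C@H]1OC(=O)/C(=C/c2cc(OC)c(OC)c(OC)c2)[C@@H]1CO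
A9 | alternative 3 | (1R,2S,5S,6S)-2-[4,5-dimethoxy-3-(triisopropylsilyloxy)phenyl]-6-(3,4,5-trimethoxyphenyl)-3,7-dioxabicyclo[3.3.0]octan-4-one | COc1cc(cc(O[Si](C(C)C)(C(C)C)C(C)C)c1OC)[C@H]1OC(=O)[C@H]2[C@@H]1CO[C@@H]2c1cc(OC)c(OC)c(OC)c1
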